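Ring B is disconnected at C7–C8: the epoxide is traced back to a C7=C8 alkene, and that alkene to two olefinic arms on a preformed ring A. The key step exploits the position of C7 and C8 between the C1 carbinol bridgehead and the C6 methyl ether: a vinyl group on C1 and a 1-methoxyallyl group on C5, cis and 1,3-diaxial across the C9 ketone, are joined by ring-closing metathesis, which closes ring B and creates the bicyclo[3.3.1]nonane in one operation. The precursor is a quinic-acid-derived ring A cyclohexanone that already carries the C3 dodecenoyl amide, the O4 silyl ether, the free C1 hydroxyl and the stereocentres C1, C3, C4, C5 and C6.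

Key step: step 14

Remark on numbering: atom numbers are those of the bicyclic target and are used for every ring A intermediate; quinic acid C1, C2, C3, C4, C5, C6 correspond to target C1, C9, C5, C4, C3, C2.

Remark on the structures: the diene ketone 21, the bicyclic enone 22 and the target 24 have the same configuration at C1, C3, C4, C5 and C6, and natural (−)-quinic acid maps onto C1, C4 and (after inversion) C3; no stereodescriptor had to be changed.

Remark on the chemistry: with C9 as carbonyl, C4 as alpha substituent and O6 as beta oxygen, the target has the syn aldol pattern at C5/C6. A closed, metal-chelated aldol of the ring A enolate (necessarily E) followed by O-methylation would be expected to give the C6 epimer, so the C6–C8 unit is introduced as commercial acrolein dimethyl acetal through an open transition state.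

Step 1
Reactants: 1 (−)-quinic acid
Product: 2 methyl quinate O3/O4-butane-2,3-diacetal
Conditions: butane-2,3-dione, HC(OMe)3, CSA (cat.), MeOH, reflux
Reagents that add atoms: butane-2,3-dione CC(=O)C(C)=O; methanol CO; trimethyl orthoformate COC(OC)OC
Why: Fischer esterification and butane-2,3-diacetal formation run in the same pot: only the trans-diequatorial O3/O4 diol can be bridged as the trans-fused bis-acetal with both methoxy groups axial (anomeric stabilization), so the axial O5–H and the tertiary O1–H stay free and no ring stereocentre is touched.

Step 2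
Reactants: 2 methyl quinate O3/O4-butane-2,3-diacetal
Product: 4 C9=C5 alkene ester, via C5 triflate 3 (not isolated)
Conditions: Tf2O, pyridine, CH2Cl2, −20 °C; then DBU, 0 °C → rt
Reagents that add atoms: none
Why: Selective triflation of the only secondary hydroxyl (the tertiary O1–H next to the ester is too hindered at −20 °C) followed by E2 elimination: the axial C5 triflate is antiperiplanar to the axial hydrogen of the C9 methylene, and loss of that hydrogen should outrun loss of H4, whose C–H bond is deactivated by the geminal acetal oxygen, so the C9=C5 alkene results and the C5 stereocentre is deliberately erased.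

Step 3
Reactants: 4 C9=C5 alkene ester
Product: 6 ene lactone diol, via triol methyl ester 5 (not isolated)
Conditions: TFA/H2O (9:1), CH2Cl2, 0 °C → rt, evaporate; then PPTS (cat.), toluene, 80 °C, MeOH distilled off
Reagents that add atoms: none
Why: Aqueous acid hydrolyses the bis-acetal and mild acid then drives an intramolecular transesterification: the C1 ester and O3–H are cis and can both become pseudoaxial on the cyclohexene, so they close the bridged five-membered lactone, which masks O3 and leaves the allylic O4–H as the only secondary alcohol.

Step 4
Reactants: 6 ene lactone diol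
Product: 7 epoxy lactone diol
Conditions: VO(acac)2 (5 mol %), t-BuOOH, CH2Cl2, 0 °C → rt
Reagents that add atoms: tert-butyl hydroperoxide CC(C)(C)OO
Why: Hydroxyl-directed vanadium-catalysed epoxidation of an allylic alcohol: the pseudoaxial O4–H and O1–H both lie on the face opposite the lactone bridge and deliver the peroxide there, so one epoxide is expected, whose two centres are transient and serve only to carry an oxygen onto C9.

Step 5
Reactants: 7 epoxy lactone diol
Product: 8 O4-TBS epoxy lactone
Conditions: TBSCl, imidazole, DMF, rt
Reagents that add atoms: tert-butyldimethylsilyl chloride CC(C)(C)[Si](C)(C)Cl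
Why: Standard silylation: the secondary O4–H reacts with TBSCl and imidazole while the tertiary bridgehead O1–H flanked by the lactone carbonyl does not, and the epoxide is inert to these conditions.

Step 6
Reactants: 8 O4-TBS epoxy lactone
Product: 9 epoxy lactol
Conditions: i-Bu2AlH (2.5 equiv), CH2Cl2, −78 °C
Reagents that add atoms: none
Why: Partial reduction of a bridged lactone with i-Bu2AlH at −78 °C stops at the stable bicyclic hemiacetal (one extra equivalent is consumed by O1–H), and the epoxide and silyl ether are not attacked at this temperature.

Step 7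
Reactants: 9 epoxy lactol
Product: 10 vinyl epoxy diol
Conditions: Ph3PCH3Br, KOtBu, THF, 0 °C → rt
Reagents that add atoms: methyltriphenylphosphonium bromide C[P+](c1ccccc1)(c1ccccc1)c1ccccc1.[Br-]
Why: Wittig methylenation of the lactol through its open hydroxy aldehyde form turns the former carboxyl carbon into the C1 vinyl group (C8 of the target) and at the same stroke releases O3–H as the only secondary alcohol; the syn relationship of O1 and the epoxide oxygen rules out epoxide migration under the basic conditions.

Step 8
Reactants: 10 vinyl epoxy diol
Product: 12 C3 azide, via C3 triflate 11 (not isolated)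
Conditions: Tf2O, pyridine, CH2Cl2, −30 °C; then NaN3, DMF, 0 °C → rt
Reagents that add atoms: sodium azide [Na+].[N-]=[N+]=[N-]
Why: Triflation of the secondary O3–H and SN2 displacement by azide with inversion place nitrogen on C3 cis to O4 and O1 as the target requires; in the favoured half-chair the triflate is equatorial and has no antiperiplanar hydrogen, which should hold back E2.

Step 9
Reactants: 12 C3 azide
Product: 13 amino diol
Conditions: LiAlH4 (4 equiv), THF, 0 °C → rt
Reagents that add atoms: none
Why: LiAlH4 reduces the azide to the amine and opens the epoxide by hydride attack at C5: trans-diaxial opening from the favoured half-chair (C1 vinyl and O4 silyl ether pseudoaxial, N3 equatorial) and the neopentyl character of C9 both point to C5, and since O1, N3 and the epoxide oxygen are all on one face no internal nucleophile or hydride carrier can reach the back side of the epoxide.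

Step 10
Reactants: 13 amino diol; 14 (E)-dodec-2-enoic acid
Product: 16 amide diol, via acid chloride 15 (not isolated)
Conditions: 14, (COCl)2, DMF (cat.), CH2Cl2, 0 °C → rt, evaporate; then 13, aq. NaHCO3/CH2Cl2, 0 °C
Reagents that add atoms: none
Why: Acylation of an amine by an acid chloride under two-phase bicarbonate conditions: the primary amine is far more nucleophilic than the secondary and tertiary hydroxyls, so only the amide should form, and the (E) geometry of the enoyl unit is not affected by oxalyl chloride activation.

Step 11
Reactants: 16 amide diol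
Product: 17 ring A hydroxy ketone
Conditions: SO3·pyridine, DMSO, i-Pr2NEt, CH2Cl2, 0 °C
Reagents that add atoms: none
Why: Parikh–Doering oxidation converts the secondary C9 carbinol into the ketone; the tertiary O1–H cannot be oxidized, activated dimethyl sulfoxide does not cleave the 1,2-diol, and the mild amine base at 0 °C should not eliminate the beta silyloxy group.

Step 12
Reactants: 17 ring A hydroxy ketone
Product: 18 bis(trimethylsilyl) enol ether
Conditions: TMSOTf (3.5 equiv), Et3N, CH2Cl2, 0 °C; cold aq. NaHCO3 wash
Reagents that add atoms: trimethylsilyl trifluoromethanesulfonate C[Si](C)(C)OS(=O)(=O)C(F)(F)F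
Why: Soft enolization with TMSOTf and triethylamine: C5 is the only enolizable position because C1 is quaternary, so a single enol silane forms, and the same reagent caps the tertiary O1–H as a trimethylsilyl ether, which keeps the alpha-ketol from rearranging or chelating in the next step.

Step 13
Reactants: 18 bis(trimethylsilyl) enol ether; 19 acrolein dimethyl acetal
Product: 21 ring A diene ketone (metathesis precursor), via O1-trimethylsilyl adduct 20 (not isolated)
Conditions: TMSOTf (0.3 equiv), 2,6-di-tert-butyl-4-methylpyridine, CH2Cl2, −78 °C; then 0.5 M HCl, THF, 0 °C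
Reagents that add atoms: none
Why: Mukaiyama-type aldol addition of an enol silane to the oxocarbenium ion generated from an acetal: attack on C5 anti to the neighbouring pseudoaxial O4 silyl ether should set C5 trans to O4 and cis to the C1 vinyl group, the open antiperiplanar transition state that keeps the vinyl group of the cation away from C4 should set C6 in the required syn relationship and deliver the methyl ether directly, addition at the acetal carbon and not at the alkene terminus is the usual course for enal acetals, and dilute acid then removes the labile tertiary trimethylsilyl ether without touching the O4 silyl ether or epimerizing C5.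

Step 14
Reactants: 21 ring A diene ketone (metathesis precursor)
Product: 22 bicyclo[3.3.1]non-7-en-9-one
Conditions: second-generation Grubbs catalyst RuCl2(H2IMes)(PCy3)(=CHPh) (10 mol %), CH2Cl2 (2 mM), 40 °C
Reagents that add atoms: none
Why: Ring-closing olefin metathesis: the ruthenium benzylidene should exchange first onto the more accessible terminus of the C5 methoxyallyl arm, and the resulting alkylidene on C7 adds to the C1 vinyl group in a [2+2] sense and cycloreverts, expelling ethylene and leaving the C7=C8 double bond. The closest known reaction type is the ring-closing metathesis of cis-2,6-dialkenylcyclohexanones to bicyclo[3.3.1]nonenones. Ring B (C1–C8–C7–C6–C5–C9) is closed as a six-membered cycloalkene across the two alpha carbons of the ring A ketone, which requires the ring A chair that carries both arms axial; that chair should be accessible because the other chair would set O1–H and the C3 amide syn-diaxial and crowd the O4 silyl ether against the C5 arm. No stereocentre is created: C1 comes from quinic acid, C5 and C6 come from step 13, and once C5 is a bridgehead it can no longer epimerize by enolization. The selectivity needed is chemoselectivity, secured by the conjugated side-chain double bond being electron-poor and internal (a poor metathesis partner), by the free tertiary allylic hydroxyl being tolerated, and by high dilution, which suppresses intermolecular metathesis of the terminal alkenes.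

Step 15
Reactants: 22 bicyclo[3.3.1]non-7-en-9-one
Product: 23 O4-TBS epoxide
Conditions: VO(acac)2 (10 mol %), t-BuOOH, CH2Cl2, rt
Reagents that add atoms: tert-butyl hydroperoxide CC(C)(C)OO
Why: Vanadium-catalysed epoxidation of a tertiary allylic alcohol: the C1 hydroxyl binds the metal and the peroxide oxygen is delivered to the convex face of C7=C8, the concave face being shielded by the C2–C3–C4 bridge of ring A, which should set C7 and C8 with the epoxide anti to ring A as in the target, while the side-chain enamide alkene, which has no allylic hydroxyl and is electron-poor, is left alone.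

Step 16
Reactants: 23 O4-TBS epoxide
Product: 24 CNP0137540.1 (target)
Conditions: HF·pyridine, pyridine, THF, 0 °C → rt
Reagents that add atoms: none
Why: Fluoride cleavage of the secondary silyl ether under buffered, slightly acidic conditions, chosen because a basic fluoride source could trigger retro-aldol cleavage of the C4–C5 bond of the beta-hydroxy ketone, whereas the epoxide, the alpha-ketol and the enamide should all survive HF·pyridine at 0 °C.

Compound list

1 | (−)-quinic acid, (1S,3R,4S,5R)-1,3,4,5-tetrahydroxycyclohexane-1-carboxylic acid | C1[C@H]([C@H]([C@@H](C[C@@]1(C(=O)O)O)O)O)O | starting material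
2 | methyl quinate with O3 and O4 (the trans diol) bridged as the (2S,3S)-2,3-dimethoxybutane-2,3-diyl bis-acetal; O1–H and O5–H free; quinic acid configuration | O[C@@]1(C(=O)OC)C[C@@H](O)[C@H]2O[C@@](OC)(C)[C@](OC)(C)O[C@@H]2C1 | intermediate
3 | C5 trifluoromethanesulfonate of 2 | O[C@@]1(C(=O)OC)C[C@@H](OS(=O)(=O)C(F)(F)F)[C@H]2O[C@@](OC)(C)[C@](OC)(C)O[C@@H]2C1 | intermediate (not isolated)
4 | alkene ester: as 2 but with a C9=C5 double bond in place of C5–OH (methyl 2,3-anhydroquinate butane-2,3-diacetal) | O[C@@]1(C(=O)OC)C=C[C@H]2O[C@@](OC)(C)[C@](OC)(C)O[C@@H]2C1 | intermediate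
5 | methyl 1,4,5-trihydroxycyclohex-2-ene-1-carboxylate with the quinic acid configuration (ester cis to O3–H, trans to O4–H) | O[C@@]1(C(=O)OC)C=C[C@@H](O)[C@H](O)C1 | intermediate (not isolated)
6 | 1,4-dihydroxy-6-oxabicyclo[3.2.1]oct-2-en-7-one: C1 carboxyl lactonized onto O3; O1–H and allylic O4–H on the face opposite the lactone bridge | O[C@]12C=C[C@@H](O)[C@H](OC1=O)C2 | intermediate
7 | epoxy lactone diol: 6 with a C9–C5 epoxide on the face of O1–H and O4–H, anti to the lactone bridge | O[C@]12[C@H]3O[C@H]3[C@@H](O)[C@H](OC1=O)C2 | intermediate
8 | O4-tert-butyldimethylsilyl ether of 7 | O[C@]12[C@H]3O[C@H]3[C@@H](O[Si](C)(C)C(C)(C)C)[C@H](OC1=O)C2 | intermediate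
9 | lactol of 8 (lactone carbonyl reduced to the hemiacetal, both anomers) | O[C@]12[C@H]3O[C@H]3[C@@H](O[Si](C)(C)C(C)(C)C)[C@H](OC1O)C2 | intermediate
10 | vinyl epoxy diol: cyclohexane with C1(OH)(vinyl), C9–C5 epoxide, O4-TBS and C3–OH; O1–H, epoxide oxygen and O4 on one face, vinyl and O3–H on the other | O[C@@]1(C=C)[C@H]2O[C@H]2[C@@H](O[Si](C)(C)C(C)(C)C)[C@H](O)C1 | intermediate
11 | C3 trifluoromethanesulfonate of 10 | O[C@@]1(C=C)[C@H]2O[C@H]2[C@@H](O[Si](C)(C)C(C)(C)C)[C@H](OS(=O)(=O)C(F)(F)F)C1 | intermediate (not isolated)
12 | C3 azide, inverted at C3: azide cis to O4, O1–H and the epoxide oxygen | O[C@@]1(C=C)[C@H]2O[C@H]2[C@@H](O[Si](C)(C)C(C)(C)C)[C@@H](N=[N+]=[N-])C1 | intermediate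
13 | amino diol: C1(OH)(vinyl), C9–OH, C5H2, O4-TBS, C3–NH2; O1–H, O9–H, O4 and N3 all cis, vinyl trans | O[C@@]1(C=C)[C@@H](O)C[C@@H](O[Si](C)(C)C(C)(C)C)[C@@H](N)C1 | intermediate
14 | (E)-dodec-2-enoic acid | CCCCCCCCC/C=C/C(=O)O | starting material
15 | (E)-dodec-2-enoyl chloride | CCCCCCCCC/C=C/C(=O)Cl | intermediate (not isolated)
16 | N-[(E)-dodec-2-enoyl] amide of 13 | O[C@@]1(C=C)[C@@H](O)C[C@@H](O[Si](C)(C)C(C)(C)C)[C@@H](NC(=O)/C=C/CCCCCCCCC)C1 | intermediate
17 | ring A hydroxy ketone: 2-hydroxy-2-vinylcyclohexanone (C9 ketone, C5H2) with O4-TBS and the C3 dodecenoyl amide; O1–H, O4 and N3 cis | O[C@@]1(C=C)C(=O)C[C@@H](O[Si](C)(C)C(C)(C)C)[C@@H](NC(=O)/C=C/CCCCCCCCC)C1 | intermediate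
18 | O1-trimethylsilyl ether and C9=C5 trimethylsilyl enol ether of 17 | C[Si](C)(C)O[C@@]1(C=C)C(O[Si](C)(C)C)=C[C@@H](O[Si](C)(C)C(C)(C)C)[C@@H](NC(=O)/C=C/CCCCCCCCC)C1 | intermediate
19 | acrolein dimethyl acetal (3,3-dimethoxyprop-1-ene) | C=CC(OC)OC | starting material
20 | O1-trimethylsilyl ether of 21 | C[Si](C)(C)O[C@@]1(C=C)C(=O)[C@H]([C@H](OC)C=C)[C@@H](O[Si](C)(C)C(C)(C)C)[C@@H](NC(=O)/C=C/CCCCCCCCC)C1 | intermediate (not isolated)
21 | ring A ketone with C1 vinyl and C5 1-methoxyallyl arms cis to each other, C5 arm trans to O4-TBS, syn C5/C6 (dodecenoyl amide, O4-TBS, free O1–H) | CCCCCCCCC/C=C/C(=O)N[C@H]1C[C@](O)(C=C)C(=O)[C@@H]([C@H]1O[Si](C)(C)C(C)(C)C)[C@H](OC)C=C | intermediate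
22 | bicyclo[3.3.1]non-7-en-9-one with C6 methyl ether (dodecenoyl amide, O4-TBS, C1–OH) | CCCCCCCCC/C=C/C(=O)N[C@H]1C[C@@]2(O)C(=O)[C@@H]([C@H]1O[Si](C)(C)C(C)(C)C)[C@H](OC)C=C2 | intermediate
23 | O4-TBS ether of the target: C7–C8 epoxide on the face anti to the C2–C3–C4 bridge, cis to the C6 methoxy group | CCCCCCCCC/C=C/C(=O)N[C@H]1C[C@@]2(O)C(=O)[C@@H]([C@H]1O[Si](C)(C)C(C)(C)C)[C@H](OC)[C@@H]1O[C@@H]12 | intermediate
24 | CNP0137540.1 | CCCCCCCCC/C=C/C(=O)N[C@H]1C[C@@]2(O)C(=O)[C@@H]([C@H]1O)[C@H](OC)[C@@H]1O[C@@H]12 | target

Total step count: 16. Longest linear sequence: 16 steps (1 → 24); acid 14 and acetal 19 are commercial.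

Steps most likely to fail

Step 13. The addition to the methoxyallyl cation may lose regio- or stereocontrol: attack at the alkene terminus of the cation, erosion of the syn C5/C6 preference, or Lewis-acid ionization of the doubly allylic O1 silyl ether. The fallback sets out from 18 and returns at 21. Enol silane 18 is treated with acrolein and a catalytic amount of tris(dimethylamino)sulfonium difluorotrimethylsilicate in THF at −78 °C; the fluoride-generated, metal-free enolate reacts through an open transition state, which should again favour the syn pattern, and silyl transfer should give the bis(trimethylsilyl) syn aldol F1. Citric acid in methanol should remove both trimethylsilyl groups to give the beta-hydroxy ketone diol F2. MeI with Ag2O and molecular sieves (neutral conditions) should then methylate the secondary allylic O6–H in preference to the tertiary O1–H and give 21.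

Step 14. The catalyst may fail to load productively on either vinyl group, since one sits on a quaternary carbinol carbon and the other next to a branched ether carbon, so that alkene isomerization or intermolecular metathesis outruns ring closure. The fallback sets out from 18 and returns at 22. Commercial (E)-4,4-dimethoxybut-2-enal is reduced with NaBH4 in methanol to (E)-4,4-dimethoxybut-2-en-1-ol F3, which is allylated with NaH and allyl bromide to the relay acetal (E)-1-(allyloxy)-4,4-dimethoxybut-2-ene F4. Addition of 18 to F4 under the conditions of step 13 should give the O1-trimethylsilyl relay adduct F5 and, after the same acidic work-up, the relay diene ketone F6, whose C5 arm ends in an allyl ether. With RuCl2(H2IMes)(PCy3)(=CHPh) at high dilution the metal loads on the unhindered allyl ether, expels 2,5-dihydrofuran to place the alkylidene on C7 and then closes onto the C1 vinyl group to give 22.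

Step 8. Substitution at the hindered C3 triflate may be outrun by elimination or by participation of the neighbouring O1–H. The fallback sets out from 10 and returns at 13. Oxidation of O3–H with 1,1,1-triacetoxy-1,1-dihydro-1,2-benziodoxol-3(1H)-one (NaHCO3 buffer, CH2Cl2) gives the epoxy ketone F7, and hydroxylamine hydrochloride with NaOAc in ethanol gives the oxime F8. LiAlH4 in THF then reduces the oxime, with hydride expected to add to C3 anti to the neighbouring O4 silyl ether so that nitrogen ends up cis to O4, and opens the epoxide at C5 in the same operation, giving 13.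

Further compounds

F1 | step 13 | bis(trimethylsilyl) syn aldol: 21 with O1–SiMe3 and with O6–SiMe3 in place of O6–Me | CCCCCCCCC/C=C/C(=O)N[C@H]1C[C@](O[Si](C)(C)C)(C=C)C(=O)[C@@H]([C@H]1O[Si](C)(C)C(C)(C)C)[C@H](O[Si](C)(C)C)C=C
F2 | step 13 | beta-hydroxy ketone diol: 21 with O6–H in place of O6–Me | CCCCCCCCC/C=C/C(=O)N[C@H]1C[C@](O)(C=C)C(=O)[C@@H]([C@H]1O[Si](C)(C)C(C)(C)C)[C@H](O)C=C
F3 | step 14 | (E)-4,4-dimethoxybut-2-en-1-ol | OC/C=C/C(OC)OC
F4 | step 14 | (E)-1-(allyloxy)-4,4-dimethoxybut-2-ene | C=CCOC/C=C/C(OC)OC
F5 | step 14 | O1-trimethylsilyl relay adduct (O1-trimethylsilyl ether of F6) | CCCCCCCCC/C=C/C(=O)N[C@H]1C[C@](O[Si](C)(C)C)(C=C)C(=O)[C@@H]([C@H]1O[Si](C)(C)C(C)(C)C)[C@H](OC)/C=C/COCC=C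
F6 | step 14 | relay diene ketone: 21 with the C5 arm extended to (E)-CH(OMe)–CH=CH–CH2–O–CH2–CH=CH2 | CCCCCCCCC/C=C/C(=O)N[C@H]1C[C@](O)(C=C)C(=O)[C@@H]([C@H]1O[Si](C)(C)C(C)(C)C)[C@H](OC)/C=C/COCC=C
F7 | step 8 | epoxy ketone: 10 with a C3 ketone in place of C3–OH | O[C@@]1(C=C)[C@H]2O[C@H]2[C@@H](O[Si](C)(C)C(C)(C)C)C(=O)C1
F8 | step 8 | oxime of F7 (either geometry) | O[C@@]1(C=C)[C@H]2O[C@H]2[C@@H](O[Si](C)(C)C(C)(C)C)C(=NO)C1
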